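## Retrosynthetic overview

1. The last operations are a global hydrogenolysis (nineteen benzyl ethers, one bromine cap) and one double galloylation of the two axial 3-hydroxyls.
2. Key disconnection: ring C of the middle unit is opened at O1–C2, together with the C4–C8 bond to the lower unit, giving an acyclic cis-epoxy carbinol and penta-O-benzylcatechin. The enabling feature is that C2 is benzylic to the electron-rich catechol ring B and vicinal to the C3 oxygen (so C2–C3 can be a cis-epoxide), O1 is a phenol oxygen of phloroglucinol ring A five atoms from C2, and C4 is benzylic to the same ring A and ionises once the ring is closed.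
3. The epoxy carbinol comes from an aryllithium and a (2S,3S)-cis-3-arylglycidaldehyde (Still–Gennari olefination, Jacobsen–Katsuki epoxidation). The aryl bromide is the 4β-adduct of tetra-O-benzylepicatechin with symmetric 3,5-bis(benzyloxy)-2,6-dibromophenol: its only free carbon becomes C6, one bromine becomes the C4a–C4 bond, the other caps C8, so the 4→6 connectivity is fixed by which oxygen closes the ring.
4. Ring order: rings A, B and C of the upper and lower units come from (−)-epicatechin and (+)-catechin; ring A of the middle unit enters as a benzene, ring B with the epoxide, and ring C of the middle unit is closed last, in the key step.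

Key step: step 11

Remarks and assumptions: flavan numbering is used throughout (O1, C2, C3, C4, C4a, C5–C8, C8a; ring A = benzo ring, ring B = 2-aryl ring, ring C = pyran ring). 3,5-Bis(benzyloxy)phenol, 3,4-bis(benzyloxy)benzaldehyde, methyl bis(2,2,2-trifluoroethyl)phosphonoacetate and 3,4,5-tris(benzyloxy)benzoic acid are taken as commercial. Compound 15 and intermediate 16 are mixtures of epimers at C4 of the middle unit (a centre that is ionised in step 11), so their SMILES leave that centre open.

## Route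

Step 1
Reactants: 1 (−)-epicatechin
Product: 2 5,7,3',4'-tetra-O-benzyl-(−)-epicatechin
Conditions: BnBr (4.4 equiv), K2CO3, DMF, 0 °C to rt
Reagents that add atoms: benzyl bromide, BrCc1ccccc1
Why: Williamson ether synthesis in which the four phenols, far more acidic than the 3-hydroxyl, are the only groups benzylated by K2CO3, with no stereocentre touched.

Step 2
Reactants: 2 5,7,3',4'-tetra-O-benzyl-(−)-epicatechin
Product: 3 4β-(2-ethoxyethoxy)-5,7,3',4'-tetra-O-benzyl-(−)-epicatechin
Conditions: DDQ (2 equiv), 2-ethoxyethanol, CH2Cl2, rt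
Reagents that add atoms: 2-ethoxyethanol, CCOCCO
Why: DDQ-mediated benzylic oxidation, in which hydride abstraction at C4 gives a cation stabilised by the 5,7-dioxygenated ring A and the alcohol adds trans to the axial 3-hydroxyl, so the new C4 centre should be 4β.

Step 3
Reactants: 4 3,5-bis(benzyloxy)phenol
Product: 5 3,5-bis(benzyloxy)-2,6-dibromophenol
Conditions: NBS (2.05 equiv), i-Pr2NH (10 mol %), CH2Cl2, 0 °C
Reagents that add atoms: N-bromosuccinimide, O=C1CCC(=O)N1Br
Why: Electrophilic aromatic bromination in which the secondary amine relays bromine to the two positions ortho to the phenolic hydroxyl, while the para carbon stays shielded by its two flanking benzyloxy groups; no stereocentre is formed.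

Step 4
Reactants: 3 4β-(2-ethoxyethoxy)-5,7,3',4'-tetra-O-benzyl-(−)-epicatechin; 5 3,5-bis(benzyloxy)-2,6-dibromophenol (3 equiv)
Product: 6 4β-[2,6-bis(benzyloxy)-3,5-dibromo-4-hydroxyphenyl]-5,7,3',4'-tetra-O-benzyl-(−)-epicatechin
Conditions: TMSOTf (20 mol %), CH2Cl2, −78 to −40 °C
Reagents that add atoms: none
Why: Friedel–Crafts alkylation by the C4 benzylic cation released from 3, in which the only unsubstituted carbon of 5 (para to OH) attacks anti to the 3-hydroxyl to give the 4β (3,4-trans) aryl flavan, and the excess of 5 outcompetes self-condensation.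

Step 5
Reactants: 7 3,4-bis(benzyloxy)benzaldehyde; 8 methyl bis(2,2,2-trifluoroethyl)phosphonoacetate
Product: 9 methyl (Z)-3-[3,4-bis(benzyloxy)phenyl]prop-2-enoate
Conditions: KN(SiMe3)2, 18-crown-6, THF, −78 °C
Reagents that add atoms: none
Why: Still–Gennari olefination (Horner–Wadsworth–Emmons reaction of a bis(trifluoroethyl) phosphonate), whose fast and irreversible elimination from the first-formed adduct should give the (Z)-enoate.

Step 6
Reactants: 9 methyl (Z)-3-[3,4-bis(benzyloxy)phenyl]prop-2-enoate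
Product: 10 methyl (2S,3S)-3-[3,4-bis(benzyloxy)phenyl]oxirane-2-carboxylate (cis)
Conditions: (S,S)-N,N'-bis(3,5-di-tert-butylsalicylidene)-1,2-cyclohexanediaminomanganese chloride (6 mol %), 4-phenylpyridine N-oxide (25 mol %), aq NaOCl (pH 11.3), CH2Cl2, 4 °C
Reagents that add atoms: sodium hypochlorite, [Na+].[O-]Cl
Why: Jacobsen–Katsuki epoxidation, a reaction suited to cis-disubstituted aryl alkenes, in which the chiral manganese salen oxo species delivers oxygen to one face of the (Z)-cinnamate so that both epoxide centres are set by the catalyst (the (S,S) complex is the mirror image of the one that converts (Z)-cinnamate esters into (2R,3R)-glycidates).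

Step 7
Reactants: 10 methyl (2S,3S)-3-[3,4-bis(benzyloxy)phenyl]oxirane-2-carboxylate
Product: 11 (2S,3S)-3-[3,4-bis(benzyloxy)phenyl]oxirane-2-carbaldehyde (cis)
Conditions: i-Bu2AlH (1.1 equiv), CH2Cl2, −78 °C; MeOH, then aq potassium sodium tartrate; used at once
Reagents that add atoms: none
Why: Partial reduction of an ester with i-Bu2AlH at −78 °C, in which the aluminium hemiacetal survives until work-up and the two epoxide centres are not touched.

Step 8
Reactants: 12 (+)-catechin
Product: 13 5,7,3',4'-tetra-O-benzyl-(+)-catechin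
Conditions: BnBr (4.4 equiv), K2CO3, DMF, 0 °C to rt
Reagents that add atoms: benzyl bromide, BrCc1ccccc1
Why: Williamson ether synthesis limited to the four phenols by the weak base, with no stereocentre touched.

Step 9
Reactants: 13 5,7,3',4'-tetra-O-benzyl-(+)-catechin
Product: 14 3,5,7,3',4'-penta-O-benzyl-(+)-catechin
Conditions: NaH, BnBr, DMF, 0 °C to rt
Reagents that add atoms: benzyl bromide, BrCc1ccccc1
Why: Williamson ether synthesis on the sodium alkoxide of the 3-hydroxyl, which masks the one secondary alcohol that must stay free of gallate, with retention at C3.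

Step 10
Reactants: 6 4β-[2,6-bis(benzyloxy)-3,5-dibromo-4-hydroxyphenyl]-5,7,3',4'-tetra-O-benzyl-(−)-epicatechin; 11 (2S,3S)-3-[3,4-bis(benzyloxy)phenyl]oxirane-2-carbaldehyde
Product: 15 epoxy diol: 4β-aryl-5,7,3',4'-tetra-O-benzyl-(−)-epicatechin whose aryl group is 2,6-bis(benzyloxy)-3-bromo-4-hydroxyphenyl carrying at C5 a CH(OH) group (both epimers) bonded to C2 of the cis-3-[3,4-bis(benzyloxy)phenyl]oxirane of 11 (oxirane centres unchanged)
Conditions: NaH (2.2 equiv), THF, 0 °C; t-BuLi (2.1 equiv), −78 °C; 11 (1.5 equiv), −78 °C; aq NH4Cl; crude product used at once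
Reagents that add atoms: none
Why: Bromine–lithium exchange followed by 1,2-addition of the aryllithium to the aldehyde, in which the two hydroxyls are first masked as sodium salts, one of the two equivalent bromines is exchanged, and the carbinol centre forms as a mixture of epimers that is harmless because this carbon is ionised in step 11.

Step 11
Reactants: 15 epoxy diol; 14 3,5,7,3',4'-penta-O-benzyl-(+)-catechin (4 equiv)
Product: 17 protected bromo trimer, via flavan-3,4-diol 16 (not isolated)
Conditions: PPTS (10 mol %), 4 Å MS, CH2Cl2, −20 °C; then 14 and BF3·OEt2 (30 mol %) added to the same flask, −78 to −30 °C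
Reagents that add atoms: none
Why: PPTS activates the epoxide and the only free phenol of ring A of the middle unit (O1) attacks the benzylic epoxide carbon C2 from the back in a 6-endo-tet opening, so that release of oxirane strain drives formation of the O1–C2 bond and of the pyran ring; the closest known reaction type is the acid-catalysed cyclisation of 2-(3-aryloxiranylmethyl)phenols to flavan-3-ols. C2 is set by inversion at the epoxide carbon and C3 is carried over unchanged from the epoxide, which together turn the cis-epoxide into the 2,3-cis (epicatechin) relationship. BF3·OEt2 then ionises the C4 hydroxyl of either epimer of 16 to the benzylic cation stabilised by ring A, with loss of water to the molecular sieves, and C8 of 14 attacks it anti to the pseudoaxial 3-hydroxyl, as in the known Lewis-acid couplings of 2,3-cis-flavan-3,4-diol derivatives with flavan-3-ols, which sets C4 as 4β (3,4-trans). The step needs O1 and not O5 to close the ring (O5 and O7 are benzyl ethers, which also fixes the 4→6 link to the upper unit), 6-endo and not 5-exo opening (C2 is benzylic to the 3,4-dialkoxyphenyl ring), ring closure before C4 arylation (the epoxide opening is irreversible under the weak acid, ionisation of the carbinol is reversible, and 14 enters only afterwards) and attack by C8 and not C6 of 14 (innate preference of the 5,7-dioxygenated chroman). The bromine at C8 of the middle unit and the excess of 14 suppress self-condensation.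

Step 12
Reactants: 17 trimer diol; 18 3,4,5-tris(benzyloxy)benzoic acid (6 equiv)
Product: 19 bis(3,4,5-tri-O-benzylgallate) of 17 at the 3-oxygens of the upper and middle units
Conditions: DCC, DMAP, CH2Cl2, rt
Reagents that add atoms: none
Why: Steglich esterification, in which DCC activates 18 and DMAP transfers the acyl group to the two free secondary 3-hydroxyls with retention, while the 3-oxygen of the lower unit is a benzyl ether.

Step 13
Reactants: 19 fully protected bromo trimer digallate
Product: 20 target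
Conditions: H2 (1 atm), Pd(OH)2/C, Et3N (2 equiv), THF/MeOH/H2O, rt
Reagents that add atoms: none
Why: Catalytic hydrogenolysis, which should cleave all nineteen benzyl ethers and the aryl C–Br bond in one operation with Et3N taking up the HBr, leaving esters, interflavan bonds and all stereocentres untouched.

## Compound list

1 | (−)-epicatechin | O[C@@H]1Cc2c(O)cc(O)cc2O[C@@H]1c1ccc(O)c(O)c1 | starting material
2 | 5,7,3',4'-tetra-O-benzyl-(−)-epicatechin | O[C@@H]1Cc2c(OCc3ccccc3)cc(OCc3ccccc3)cc2O[C@@H]1c1ccc(OCc2ccccc2)c(OCc2ccccc2)c1 | intermediate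
3 | 4β-(2-ethoxyethoxy)-5,7,3',4'-tetra-O-benzyl-(−)-epicatechin | O[C@@H]1[C@@H](OCCOCC)c2c(OCc3ccccc3)cc(OCc3ccccc3)cc2O[C@@H]1c1ccc(OCc2ccccc2)c(OCc2ccccc2)c1 | intermediate
4 | 3,5-bis(benzyloxy)phenol | Oc1cc(OCc2ccccc2)cc(OCc2ccccc2)c1 | starting material
5 | 3,5-bis(benzyloxy)-2,6-dibromophenol | Oc1c(Br)c(OCc2ccccc2)cc(OCc2ccccc2)c1Br | intermediate
6 | 4β-[2,6-bis(benzyloxy)-3,5-dibromo-4-hydroxyphenyl]-5,7,3',4'-tetra-O-benzyl-(−)-epicatechin | O[C@@H]1[C@@H](c2c(OCc3ccccc3)c(Br)c(O)c(Br)c2OCc3ccccc3)c2c(OCc3ccccc3)cc(OCc3ccccc3)cc2O[C@@H]1c1ccc(OCc2ccccc2)c(OCc2ccccc2)c1 | intermediate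
7 | 3,4-bis(benzyloxy)benzaldehyde | O=Cc1ccc(OCc2ccccc2)c(OCc2ccccc2)c1 | starting material
8 | methyl bis(2,2,2-trifluoroethyl)phosphonoacetate | COC(=O)CP(=O)(OCC(F)(F)F)OCC(F)(F)F | starting material
9 | methyl (Z)-3-[3,4-bis(benzyloxy)phenyl]prop-2-enoate | COC(=O)/C=C\c1ccc(OCc2ccccc2)c(OCc2ccccc2)c1 | intermediate
10 | methyl (2S,3S)-3-[3,4-bis(benzyloxy)phenyl]oxirane-2-carboxylate | COC(=O)[C@H]1O[C@H]1c1ccc(OCc2ccccc2)c(OCc2ccccc2)c1 | intermediate
11 | (2S,3S)-3-[3,4-bis(benzyloxy)phenyl]oxirane-2-carbaldehyde | O=C[C@H]1O[C@H]1c1ccc(OCc2ccccc2)c(OCc2ccccc2)c1 | intermediate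
12 | (+)-catechin | O[C@H]1Cc2c(O)cc(O)cc2O[C@@H]1c1ccc(O)c(O)c1 | starting material
13 | 5,7,3',4'-tetra-O-benzyl-(+)-catechin | O[C@H]1Cc2c(OCc3ccccc3)cc(OCc3ccccc3)cc2O[C@@H]1c1ccc(OCc2ccccc2)c(OCc2ccccc2)c1 | intermediate
14 | 3,5,7,3',4'-penta-O-benzyl-(+)-catechin | c1ccccc1CO[C@H]1Cc2c(OCc3ccccc3)cc(OCc3ccccc3)cc2O[C@@H]1c1ccc(OCc2ccccc2)c(OCc2ccccc2)c1 | intermediate
15 | epoxy diol (upper unit linked 4β to the open-chain middle unit; mixture of epimers at the carbinol carbon) | O[C@@H]1[C@@H](c2c(OCc3ccccc3)c(Br)c(O)c(C(O)[C@H]3O[C@H]3c3ccc(OCc4ccccc4)c(OCc4ccccc4)c3)c2OCc3ccccc3)c2c(OCc3ccccc3)cc(OCc3ccccc3)cc2O[C@@H]1c1ccc(OCc2ccccc2)c(OCc2ccccc2)c1 | intermediate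
16 | flavan-3,4-diol: tetra-O-benzylepicatechin-(4β→6)-8-bromo-5,7,3',4'-tetra-O-benzyl-2,3-cis-flavan-3,4-diol (mixture of epimers at C4 of the middle unit) | O[C@@H]1[C@@H](c2c(OCc5ccccc5)c(Br)c3c(c2OCc5ccccc5)C(O)[C@@H](O)[C@@H](c2ccc(OCc5ccccc5)c(OCc5ccccc5)c2)O3)c2c(OCc5ccccc5)cc(OCc5ccccc5)cc2O[C@@H]1c1ccc(OCc5ccccc5)c(OCc5ccccc5)c1 | intermediate
17 | protected bromo trimer (3-OH of upper and middle units free) | O[C@@H]1[C@@H](c2c(OCc5ccccc5)c(Br)c3c(c2OCc5ccccc5)[C@H](c2c(OCc5ccccc5)cc(OCc5ccccc5)c4c2O[C@H](c2ccc(OCc5ccccc5)c(OCc5ccccc5)c2)[C@@H](OCc5ccccc5)C4)[C@@H](O)[C@@H](c2ccc(OCc5ccccc5)c(OCc5ccccc5)c2)O3)c2c(OCc5ccccc5)cc(OCc5ccccc5)cc2O[C@@H]1c1ccc(OCc5ccccc5)c(OCc5ccccc5)c1 | intermediate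
18 | 3,4,5-tris(benzyloxy)benzoic acid | OC(=O)c1cc(OCc2ccccc2)c(OCc2ccccc2)c(OCc2ccccc2)c1 | starting material
19 | bis(3,4,5-tri-O-benzylgallate) of 17 (fully protected, 8-bromo on the middle unit) | O=C(O[C@@H]1[C@@H](c2c(OCc5ccccc5)c(Br)c3c(c2OCc5ccccc5)[C@H](c2c(OCc5ccccc5)cc(OCc5ccccc5)c4c2O[C@H](c2ccc(OCc5ccccc5)c(OCc5ccccc5)c2)[C@@H](OCc5ccccc5)C4)[C@@H](OC(=O)c2cc(OCc5ccccc5)c(OCc5ccccc5)c(OCc5ccccc5)c2)[C@@H](c2ccc(OCc5ccccc5)c(OCc5ccccc5)c2)O3)c2c(OCc5ccccc5)cc(OCc5ccccc5)cc2O[C@@H]1c1ccc(OCc5ccccc5)c(OCc5ccccc5)c1)c1cc(OCc5ccccc5)c(OCc5ccccc5)c(OCc5ccccc5)c1 | intermediate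
20 | target | O=C(O[C@@H]1[C@@H](c2c(O)cc3c(c2O)[C@H](c2c(O)cc(O)c4c2O[C@H](c2ccc(O)c(O)c2)[C@@H](O)C4)[C@@H](OC(=O)c2cc(O)c(O)c(O)c2)[C@@H](c2ccc(O)c(O)c2)O3)c2c(O)cc(O)cc2O[C@@H]1c1ccc(O)c(O)c1)c1cc(O)c(O)c(O)c1 | target

## Step count and risks

Total step count: 13. Longest linear sequence: 7 steps (steps 1, 2, 4, 10, 11, 12 and 13, from (−)-epicatechin).

Steps most likely to fail:

**Step 11.** The very electron-rich benzylic epoxide may open with carbocation character, which would erode the 2,3-cis relationship or lead to a hydride shift to a ketone. The C4 carbinol may ionise and be captured before the pyran ring has closed, with loss of facial control at C4. The congested C4 cation may be attacked only slowly by 14. The fallback gives up the de novo ring construction and takes the middle unit from the chiral pool; it sets out from 2 and 3 and comes back at 17. Bromination of 2 with NBS in CH2Cl2 at −78 °C should give 8-bromo-5,7,3',4'-tetra-O-benzyl-(−)-epicatechin F1. TMSOTf-mediated Friedel–Crafts coupling of 3 with F1, whose only free ring A carbon is C6, should give tetra-O-benzylepicatechin-(4β→6)-8-bromo-tetra-O-benzylepicatechin F2. DDQ oxidation of F2 in the presence of 2-ethoxyethanol should functionalise the exposed C4 methylene of its lower unit in preference to the buried triarylmethine hydrogen and give the 4β-(2-ethoxyethoxy) dimer F3. TMSOTf-mediated coupling of F3 with 14 should then give 17.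

**Step 10.** Halogen–metal exchange on the electron-rich bromophenoxide may be incomplete, the polyanion may transfer a proton to the aryllithium, and the epoxy aldehyde may decompose or epimerise under the basic conditions before the congested aryl anion adds. The fallback replaces the carbonyl addition by an acylation–reduction sequence with a storable acyl donor; it sets out from 10 and 6 and comes back at 15. Treatment of 10 with N,O-dimethylhydroxylamine hydrochloride and i-PrMgCl in THF at −20 °C should give (2S,3S)-3-[3,4-bis(benzyloxy)phenyl]-N-methoxy-N-methyloxirane-2-carboxamide F4. The aryllithium generated from 6 as in step 10 should add to F4, which tolerates warming to −20 °C, and the chelated adduct should release on work-up the cis-epoxy ketone F5 (the ketone analogue of 15). Luche reduction of F5 (NaBH4, CeCl3, MeOH/THF, −78 °C) should give 15.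

**Step 4.** The single free carbon of 5 is flanked by two benzyloxy groups and deactivated by two bromines, so attack on the cation of 3 may be slower than self-condensation of 3 through the ring A positions of other molecules. The fallback uses the unhindered parent phenol as nucleophile and installs protecting groups and bromines afterwards, which also removes any doubt about the regiochemistry of step 3; it sets out from 3 and comes back at 6. Coupling of 3 with excess phloroglucinol (TMSOTf, THF/CH2Cl2, −78 °C) should give 4β-(2,4,6-trihydroxyphenyl)-5,7,3',4'-tetra-O-benzyl-(−)-epicatechin F6. Silylation with TBDPSCl and imidazole should take place at the one unhindered phenol para to the flavanyl group and give the 4-(tert-butyldiphenylsilyloxy)-2,6-dihydroxyphenyl compound F7. Benzylation of the two flanking phenols (BnBr, K2CO3, acetone) should give the 2,6-bis(benzyloxy)-4-(tert-butyldiphenylsilyloxy)phenyl compound F8. Removal of the silyl group (Bu4NF, AcOH, THF) should give 4β-[2,6-bis(benzyloxy)-4-hydroxyphenyl]-5,7,3',4'-tetra-O-benzyl-(−)-epicatechin F9. Bromination of F9 with NBS (2 equiv) and catalytic i-Pr2NH in CH2Cl2 at −78 °C should give 6, because the free phenol directs bromine to its two ortho carbons, the only free positions of that ring, faster than the benzyl-ether ring A of the upper unit reacts.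

Further compounds
F1 | step 11 | 8-bromo-5,7,3',4'-tetra-O-benzyl-(−)-epicatechin | O[C@@H]1Cc2c(OCc3ccccc3)cc(OCc3ccccc3)c(Br)c2O[C@@H]1c1ccc(OCc2ccccc2)c(OCc2ccccc2)c1
F2 | step 11 | tetra-O-benzylepicatechin-(4β→6)-8-bromo-tetra-O-benzylepicatechin | O[C@@H]1[C@@H](c2c(OCc5ccccc5)c(Br)c3c(c2OCc5ccccc5)C[C@@H](O)[C@@H](c2ccc(OCc5ccccc5)c(OCc5ccccc5)c2)O3)c2c(OCc5ccccc5)cc(OCc5ccccc5)cc2O[C@@H]1c1ccc(OCc5ccccc5)c(OCc5ccccc5)c1
F3 | step 11 | tetra-O-benzylepicatechin-(4β→6)-8-bromo-4β-(2-ethoxyethoxy)-tetra-O-benzylepicatechin | O[C@@H]1[C@@H](c2c(OCc5ccccc5)c(Br)c3c(c2OCc5ccccc5)[C@H](OCCOCC)[C@@H](O)[C@@H](c2ccc(OCc5ccccc5)c(OCc5ccccc5)c2)O3)c2c(OCc5ccccc5)cc(OCc5ccccc5)cc2O[C@@H]1c1ccc(OCc5ccccc5)c(OCc5ccccc5)c1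
F4 | step 10 | (2S,3S)-3-[3,4-bis(benzyloxy)phenyl]-N-methoxy-N-methyloxirane-2-carboxamide | CON(C)C(=O)[C@H]1O[C@H]1c1ccc(OCc2ccccc2)c(OCc2ccccc2)c1
F5 | step 10 | cis-epoxy ketone (ketone analogue of 15) | O[C@@H]1[C@@H](c2c(OCc3ccccc3)c(Br)c(O)c(C(=O)[C@H]3O[C@H]3c3ccc(OCc4ccccc4)c(OCc4ccccc4)c3)c2OCc3ccccc3)c2c(OCc3ccccc3)cc(OCc3ccccc3)cc2O[C@@H]1c1ccc(OCc2ccccc2)c(OCc2ccccc2)c1
F6 | step 4 | 4β-(2,4,6-trihydroxyphenyl)-5,7,3',4'-tetra-O-benzyl-(−)-epicatechin | O[C@@H]1[C@@H](c2c(O)cc(O)cc2O)c2c(OCc3ccccc3)cc(OCc3ccccc3)cc2O[C@@H]1c1ccc(OCc2ccccc2)c(OCc2ccccc2)c1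
F7 | step 4 | 4β-[4-(tert-butyldiphenylsilyloxy)-2,6-dihydroxyphenyl]-5,7,3',4'-tetra-O-benzyl-(−)-epicatechin | O[C@@H]1[C@@H](c2c(O)cc(O[Si](c3ccccc3)(c3ccccc3)C(C)(C)C)cc2O)c2c(OCc3ccccc3)cc(OCc3ccccc3)cc2O[C@@H]1c1ccc(OCc2ccccc2)c(OCc2ccccc2)c1
F8 | step 4 | 4β-[2,6-bis(benzyloxy)-4-(tert-butyldiphenylsilyloxy)phenyl]-5,7,3',4'-tetra-O-benzyl-(−)-epicatechin | O[C@@H]1[C@@H](c2c(OCc3ccccc3)cc(O[Si](c3ccccc3)(c3ccccc3)C(C)(C)C)cc2OCc3ccccc3)c2c(OCc3ccccc3)cc(OCc3ccccc3)cc2O[C@@H]1c1ccc(OCc2ccccc2)c(OCc2ccccc2)c1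
F9 | step 4 | 4β-[2,6-bis(benzyloxy)-4-hydroxyphenyl]-5,7,3',4'-tetra-O-benzyl-(−)-epicatechin | O[C@@H]1[C@@H](c2c(OCc3ccccc3)cc(O)cc2OCc3ccccc3)c2c(OCc3ccccc3)cc(OCc3ccccc3)cc2O[C@@H]1c1ccc(OCc2ccccc2)c(OCc2ccccc2)c1
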